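The route rests on cutting ring A at C7–C8 and C8a–C4a. A thermal cyclobutenone–siloxyalkyne benzannulation builds this ring in one operation and exploits its defining feature: a hexasubstituted benzene whose three oxygens at C5, C7 and C8a flank C6-methyl and the Cα-bearing C8 and must be distinguished; they emerge as benzyl ether, free phenol and silyl ether. The precursors are a triisopropylsiloxyalkyne that already carries Cα (S, with its isobutyl group) and ring D as a benzyl enol ether, and 3-benzyloxy-4-methylcyclobutenone. Ring C follows through O8a via a chromone and ligand-controlled phenyl addition at C2; one neutral hydrogenolysis ends the synthesis.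

Key step: step 7

Remark on labels: C2–C8a, Cα and rings A, C and D follow the flavanone numbering of the target; in the target Cα is S and C2 is R, and ring D is symmetric about its Cα-bearing carbon, so it gives one enol ether only.
Remark on protection: benzyl is placed on O5, O7 and the ring D enol so that the last step is neutral; acid at the end would risk C2 epimerisation and cyclodehydration between the C7 hydroxyl and ring D.
Remark on ligands: in steps 2 and 12 the antipode named is the one expected by analogy; the mirror-image ligand is used if a pilot run shows the opposite sense.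

Step 1
Reactants: 1 syncarpic acid (2,2,4,4-tetramethylcyclohexane-1,3,5-trione); 2 isovaleraldehyde (3-methylbutanal)
Product: 3 2,2,4,4-tetramethyl-6-(3-methylbutylidene)cyclohexane-1,3,5-trione
Conditions: 2 (1.5 equiv), piperidine (10 mol%), AcOH (10 mol%), 4 Å sieves, CH2Cl2, 0 °C → rt; used crude
Reagents that add atoms: none
Why: Knoevenagel condensation of the cyclic 1,3-dione with the aldehyde, in which the flanking gem-dimethyl groups should hold back a second Michael addition; the symmetric ring allows no alkene isomers.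

Step 2
Reactants: 3 alkylidene trione; 4 trimethylsilylacetylene
Product: 5 3-hydroxy-4,4,6,6-tetramethyl-2-[(3R)-5-methyl-1-(trimethylsilyl)hex-1-yn-3-yl]cyclohex-2-ene-1,5-dione
Conditions: Cu(OAc)2·H2O (10 mol%), sodium L-ascorbate (20 mol%), (R,Ra)-N-PINAP (10 mol%), H2O, 0 °C; EDTA wash
Reagents that add atoms: none
Why: Proposed new method: a monovalent copper acetylide formed in water from 4 should add to the β-carbon of the s-cis alkylidene dicarbonyl while the P,N ligand shields one face (attack on the Re face sets Cα in the target arrangement, the descriptor being R here only because silicon raises the alkynyl priority), and water should protonate the copper diketonate to release enol and catalyst; the closest known reaction is the copper/PINAP conjugate alkynylation of alkylidene Meldrum's acids, carried over here to an alkylidene cyclic triketone of similar electrophilicity and to a silylacetylene.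

Step 3
Reactants: 5 silylalkyne enol
Product: 7 3-(benzyloxy)-4,4,6,6-tetramethyl-2-[(3S)-5-methylhex-1-yn-3-yl]cyclohex-2-ene-1,5-dione, via silylalkyne benzyl ether 6 (not isolated)
Conditions: BnBr, Cs2CO3, DMF, 0 °C → rt; then MeOH, rt
Reagents that add atoms: benzyl bromide, BrCc1ccccc1
Why: Williamson-type O-alkylation of the hindered triketone enolate (C-benzylation would build a quaternary centre next to Cα), followed by carbonate/methanol cleavage of the C–Si bond only after the enol oxygen is capped, so that it cannot cyclise onto the free alkyne.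

Step 4
Reactants: 7 terminal alkyne
Product: 10 3-(benzyloxy)-4,4,6,6-tetramethyl-2-{(3S)-5-methyl-1-[(triisopropylsilyl)oxy]hex-1-yn-3-yl}cyclohex-2-ene-1,5-dione, via lithium acetylide 8 (not isolated), via lithium ynolate 9 (not isolated)
Conditions: LiN(SiMe3)2, THF, −78 °C; t-BuOOLi (from t-BuOOH + LiN(SiMe3)2), −78 → 0 °C; TIPSOTf, −78 °C
Reagents that add atoms: tert-butyl hydroperoxide, CC(C)(C)OO; triisopropylsilyl trifluoromethanesulfonate, CC(C)[Si](OS(=O)(=O)C(F)(F)F)(C(C)C)C(C)C
Why: Oxidation of a lithium acetylide by lithium tert-butyl peroxide gives the ynolate, which the silyl triflate traps on oxygen; only a non-nucleophilic amide base is present, so the hindered ring D carbonyls and the weakly acidic Cα–H should stay untouched.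

Step 5
Reactants: 11 benzyl alcohol; 12 trichloroethylene
Product: 16 benzyloxyacetylene, via dichlorovinyl ether 13 (not isolated), via chloroalkynyl ether 14 (not isolated), via lithium alkynyl ether 15 (not isolated)
Conditions: KH, THF, 0 °C; Cl2C=CHCl, −50 °C → rt; n-BuLi (2.3 equiv), −78 → −40 °C; MeOH, −78 °C; kept cold in solution
Reagents that add atoms: none
Why: Standard alkoxyacetylene synthesis from an alcohol: the alkoxide replaces one chloride of trichloroethylene, n-BuLi effects dehydrochlorination and chlorine–lithium exchange, and the lithium alkynyl ether is protonated cold.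

Step 6
Reactants: 16 benzyloxyacetylene; 17 propionyl chloride
Product: 19 3-(benzyloxy)-4-methylcyclobut-2-en-1-one (racemic at C4), via methylketene 18 (not isolated)
Conditions: Et3N, Et2O, 0 °C → rt
Reagents that add atoms: none
Why: Dehydrochlorination gives methylketene, whose carbonyl carbon bonds to the unsubstituted alkyne carbon in a ketene–alkoxyalkyne [2+2] cycloaddition, which places methyl at C4 and benzyloxy at C3.

Step 7
Reactants: 10 siloxyalkyne; 19 cyclobutenone
Product: 24 3-(benzyloxy)-6-[(1S)-1-(2-(benzyloxy)-3,3,5,5-tetramethyl-4,6-dioxocyclohex-1-en-1-yl)-3-methylbutyl]-2-methyl-5-[(triisopropylsilyl)oxy]phenol, via vinylketene 20 (not isolated), via vinylcyclobutenone 21 (not isolated), via dienylketene 22 (not isolated), via cyclohexadienone 23 (not isolated)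
Conditions: 19 (1.5 equiv), degassed toluene, 80 °C then 110 °C, sealed tube
Reagents that add atoms: none
Why: Four-electron electrocyclic opening of 19 gives vinylketene 20; its ketene carbon (future C7) is attacked by the Cα-bearing alkyne carbon (future C8) while the oxygenated alkyne carbon (future C8a) bonds to the ketene α-carbon (future C4a) in a [2+2] cycloaddition, and the resulting 21 reopens to dienylketene 22. Ring A is closed by a thermally allowed six-electron electrocyclisation between C6 and C7, and dienone 23 tautomerises to the phenol. The closest known reaction is the Danheiser benzannulation of cyclobutenones with siloxyalkynes to resorcinol monosilyl ethers, 3-alkoxycyclobutenones being its less common partners. No stereocentre is created: Cα is a spectator in a neutral thermal cascade, and the transient sp3 centre and alkene geometries of 20–23 are erased on aromatisation. The selectivity needed is regiochemical and is secured by the polarity of the ynol ether, which should leave O7 as free phenol, O8a as silyl ether and O5 as benzyl ether.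

Step 8
Reactants: 24 ring A phenol
Product: 25 2-{(1S)-1-[2,4-bis(benzyloxy)-3-methyl-6-(triisopropylsilyloxy)phenyl]-3-methylbutyl}-3-(benzyloxy)-4,4,6,6-tetramethylcyclohex-2-ene-1,5-dione
Conditions: BnBr, K2CO3, DMF, rt → 50 °C
Reagents that add atoms: benzyl bromide, BrCc1ccccc1
Why: Williamson benzylation of the only free phenol (O7), under carbonate conditions that should leave the aryl silyl ether and the benzyl enol ether intact.

Step 9
Reactants: 25 fully protected arene
Product: 26 2-{(1S)-1-[5-acetyl-2,4-bis(benzyloxy)-3-methyl-6-(triisopropylsilyloxy)phenyl]-3-methylbutyl}-3-(benzyloxy)-4,4,6,6-tetramethylcyclohex-2-ene-1,5-dione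
Conditions: AcOH, (CF3CO)2O, CH2Cl2, 0 °C → rt
Reagents that add atoms: acetic acid, CC(=O)O
Why: Friedel–Crafts acylation by the mixed acetic trifluoroacetic anhydride at C4a, the single unsubstituted ring position and activated by three oxygens, without a metal Lewis acid that could strip the benzyl ethers by chelation; any silyl loss here converges in step 10.

Step 10
Reactants: 26 aryl ketone
Product: 27 2-{(1S)-1-[3-acetyl-4,6-bis(benzyloxy)-2-hydroxy-5-methylphenyl]-3-methylbutyl}-3-(benzyloxy)-4,4,6,6-tetramethylcyclohex-2-ene-1,5-dione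
Conditions: Bu4NF, AcOH, THF, 0 °C
Reagents that add atoms: none
Why: Buffered fluoride cleaves the aryl Si–O bond and frees only the C8a hydroxyl, which hydrogen-bonds to the new ketone.

Step 11
Reactants: 27 hydroxy ketone
Product: 29 5,7-bis(benzyloxy)-8-[(1S)-1-(2-(benzyloxy)-3,3,5,5-tetramethyl-4,6-dioxocyclohex-1-en-1-yl)-3-methylbutyl]-6-methyl-4H-chromen-4-one, via enaminone 28 (not isolated)
Conditions: Me2NCH(OMe)2, toluene, 90 °C; then AcOH, 60 °C
Reagents that add atoms: N,N-dimethylformamide dimethyl acetal, COC(OC)N(C)C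
Why: Enaminone route to chromones: the methyl ketone condenses with the formamide acetal and acid promotes addition of the C8a hydroxyl with loss of dimethylamine; O5 is blocked, so ring C can close only through O8a.

Step 12
Reactants: 29 chromone; 30 phenylboronic acid
Product: 31 (2R)-5,7-bis(benzyloxy)-8-[(1S)-1-(2-(benzyloxy)-3,3,5,5-tetramethyl-4,6-dioxocyclohex-1-en-1-yl)-3-methylbutyl]-6-methyl-2-phenyl-2,3-dihydro-4H-chromen-4-one
Conditions: Pd(OCOCF3)2 (10 mol%), (S)-t-BuPyOx (12 mol%), NH4PF6, H2O, ClCH2CH2Cl, 60 °C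
Reagents that add atoms: none
Why: Palladium-catalysed asymmetric conjugate addition of an arylboronic acid to a chromone with a pyridine–oxazoline ligand, the ligand setting the face of phenyl transfer to C2 (2R expected from the (S)-ligand by the facial model for cyclic enones) in a neutral medium that avoids retro-oxa-Michael epimerisation.

Step 13
Reactants: 31 protected flavanone
Product: 32 (2R)-5,7-dihydroxy-8-[(1S)-1-(2-hydroxy-3,3,5,5-tetramethyl-4,6-dioxocyclohex-1-en-1-yl)-3-methylbutyl]-6-methyl-2-phenyl-2,3-dihydro-4H-chromen-4-one (CNP0249552.1)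
Conditions: H2 (1 atm), Pd/C (10 wt% Pd), EtOAc, rt, monitored
Reagents that add atoms: none
Why: Hydrogenolysis of the two aryl benzyl ethers and the vinylogous benzyl ester under neutral conditions should leave C2 and Cα untouched.

Compound list
1 | syncarpic acid (2,2,4,4-tetramethylcyclohexane-1,3,5-trione) | CC1(C)C(=O)CC(=O)C(C)(C)C1=O | starting material
2 | isovaleraldehyde (3-methylbutanal) | CC(C)CC=O | starting material
3 | 2,2,4,4-tetramethyl-6-(3-methylbutylidene)cyclohexane-1,3,5-trione | CC(C)CC=C1C(=O)C(C)(C)C(=O)C(C)(C)C1=O | intermediate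
4 | trimethylsilylacetylene | C#C[Si](C)(C)C | starting material
5 | 3-hydroxy-4,4,6,6-tetramethyl-2-[(3R)-5-methyl-1-(trimethylsilyl)hex-1-yn-3-yl]cyclohex-2-ene-1,5-dione (Cα arranged as in the target) | C[Si](C)(C)C#C[C@H](CC(C)C)C1=C(O)C(C)(C)C(=O)C(C)(C)C1=O | intermediate
6 | benzyl enol ether of 5 | C[Si](C)(C)C#C[C@H](CC(C)C)C1=C(OCc2ccccc2)C(C)(C)C(=O)C(C)(C)C1=O | intermediate (not isolated)
7 | 3-(benzyloxy)-4,4,6,6-tetramethyl-2-[(3S)-5-methylhex-1-yn-3-yl]cyclohex-2-ene-1,5-dione | C#C[C@H](CC(C)C)C1=C(OCc2ccccc2)C(C)(C)C(=O)C(C)(C)C1=O | intermediate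
8 | lithium acetylide of 7 | [Li]C#C[C@H](CC(C)C)C1=C(OCc2ccccc2)C(C)(C)C(=O)C(C)(C)C1=O | intermediate (not isolated)
9 | lithium ynolate from 8 | [Li+].[O-]C#C[C@H](CC(C)C)C1=C(OCc2ccccc2)C(C)(C)C(=O)C(C)(C)C1=O | intermediate (not isolated)
10 | 3-(benzyloxy)-4,4,6,6-tetramethyl-2-{(3S)-5-methyl-1-[(triisopropylsilyl)oxy]hex-1-yn-3-yl}cyclohex-2-ene-1,5-dione (siloxyalkyne carrying Cα and ring D) | CC(C)[Si](OC#C[C@H](CC(C)C)C1=C(OCc2ccccc2)C(C)(C)C(=O)C(C)(C)C1=O)(C(C)C)C(C)C | intermediate
11 | benzyl alcohol | OCc1ccccc1 | starting material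
12 | trichloroethylene | ClC=C(Cl)Cl | starting material
13 | benzyl (E)-1,2-dichlorovinyl ether | Cl/C=C(/Cl)OCc1ccccc1 | intermediate (not isolated)
14 | benzyl chloroethynyl ether | ClC#COCc1ccccc1 | intermediate (not isolated)
15 | lithium benzyloxyacetylide | [Li]C#COCc1ccccc1 | intermediate (not isolated)
16 | benzyloxyacetylene | C#COCc1ccccc1 | intermediate
17 | propionyl chloride | CCC(=O)Cl | starting material
18 | methylketene | CC=C=O | intermediate (not isolated)
19 | 3-(benzyloxy)-4-methylcyclobut-2-en-1-one (racemic) | CC1C(OCc2ccccc2)=CC1=O | intermediate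
20 | 3-(benzyloxy)penta-1,3-dien-1-one (vinylketene; alkene geometry not controlled) | CC=C(OCc1ccccc1)C=C=O | intermediate (not isolated)
21 | [2+2] adduct: 4-[1-(benzyloxy)prop-1-enyl]-3-(triisopropylsilyloxy)cyclobut-2-en-1-one bearing the Cα/ring D unit at C2 (ring sp3 centre and alkene geometry not controlled) | O=C1C(C(OCc2ccccc2)=CC)C(O[Si](C(C)C)(C(C)C)C(C)C)=C1[C@H](CC(C)C)C3=C(OCc4ccccc4)C(C)(C)C(=O)C(C)(C)C3=O | intermediate (not isolated)
22 | dienylketene from ring opening of 21 (alkene geometries not controlled) | CC=C(OCc1ccccc1)C=C(O[Si](C(C)C)(C(C)C)C(C)C)C(=C=O)[C@H](CC(C)C)C2=C(OCc3ccccc3)C(C)(C)C(=O)C(C)(C)C2=O | intermediate (not isolated)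
23 | 5-(benzyloxy)-6-methyl-3-(triisopropylsilyloxy)cyclohexa-2,4-dien-1-one bearing the Cα/ring D unit at C2 (C6 not controlled) | CC1C(=O)C([C@H](CC(C)C)C2=C(OCc3ccccc3)C(C)(C)C(=O)C(C)(C)C2=O)=C(O[Si](C(C)C)(C(C)C)C(C)C)C=C1OCc4ccccc4 | intermediate (not isolated)
24 | 3-(benzyloxy)-6-[(1S)-1-(2-(benzyloxy)-3,3,5,5-tetramethyl-4,6-dioxocyclohex-1-en-1-yl)-3-methylbutyl]-2-methyl-5-[(triisopropylsilyl)oxy]phenol (ring A: O7 free, O8a silylated, O5 benzylated) | Cc1c(OCc2ccccc2)cc(O[Si](C(C)C)(C(C)C)C(C)C)c([C@H](CC(C)C)C3=C(OCc4ccccc4)C(C)(C)C(=O)C(C)(C)C3=O)c1O | intermediate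
25 | 2-{(1S)-1-[2,4-bis(benzyloxy)-3-methyl-6-(triisopropylsilyloxy)phenyl]-3-methylbutyl}-3-(benzyloxy)-4,4,6,6-tetramethylcyclohex-2-ene-1,5-dione | Cc1c(OCc2ccccc2)cc(O[Si](C(C)C)(C(C)C)C(C)C)c([C@H](CC(C)C)C3=C(OCc4ccccc4)C(C)(C)C(=O)C(C)(C)C3=O)c1OCc5ccccc5 | intermediate
26 | 2-{(1S)-1-[5-acetyl-2,4-bis(benzyloxy)-3-methyl-6-(triisopropylsilyloxy)phenyl]-3-methylbutyl}-3-(benzyloxy)-4,4,6,6-tetramethylcyclohex-2-ene-1,5-dione | Cc1c(OCc2ccccc2)c(C(C)=O)c(O[Si](C(C)C)(C(C)C)C(C)C)c([C@H](CC(C)C)C3=C(OCc4ccccc4)C(C)(C)C(=O)C(C)(C)C3=O)c1OCc5ccccc5 | intermediate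
27 | 2-{(1S)-1-[3-acetyl-4,6-bis(benzyloxy)-2-hydroxy-5-methylphenyl]-3-methylbutyl}-3-(benzyloxy)-4,4,6,6-tetramethylcyclohex-2-ene-1,5-dione | Cc1c(OCc2ccccc2)c(C(C)=O)c(O)c([C@H](CC(C)C)C3=C(OCc4ccccc4)C(C)(C)C(=O)C(C)(C)C3=O)c1OCc5ccccc5 | intermediate
28 | (E)-3-(dimethylamino)prop-2-enoyl analogue of 27 (enaminone) | Cc1c(OCc2ccccc2)c(C(=O)/C=C/N(C)C)c(O)c([C@H](CC(C)C)C3=C(OCc4ccccc4)C(C)(C)C(=O)C(C)(C)C3=O)c1OCc5ccccc5 | intermediate (not isolated)
29 | 5,7-bis(benzyloxy)-8-[(1S)-1-(2-(benzyloxy)-3,3,5,5-tetramethyl-4,6-dioxocyclohex-1-en-1-yl)-3-methylbutyl]-6-methyl-4H-chromen-4-one | Cc1c(OCc2ccccc2)c6c(occc6=O)c([C@H](CC(C)C)C3=C(OCc4ccccc4)C(C)(C)C(=O)C(C)(C)C3=O)c1OCc5ccccc5 | intermediate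
30 | phenylboronic acid | OB(O)c1ccccc1 | starting material
31 | (2R)-5,7-bis(benzyloxy)-8-[(1S)-1-(2-(benzyloxy)-3,3,5,5-tetramethyl-4,6-dioxocyclohex-1-en-1-yl)-3-methylbutyl]-6-methyl-2-phenyl-2,3-dihydro-4H-chromen-4-one | Cc1c(OCc4ccccc4)c2c(c([C@H](CC(C)C)C3=C(OCc5ccccc5)C(C)(C)C(=O)C(C)(C)C3=O)c1OCc6ccccc6)O[C@@H](c7ccccc7)CC2=O | intermediate
32 | (2R)-5,7-dihydroxy-8-[(1S)-1-(2-hydroxy-3,3,5,5-tetramethyl-4,6-dioxocyclohex-1-en-1-yl)-3-methylbutyl]-6-methyl-2-phenyl-2,3-dihydro-4H-chromen-4-one (CNP0249552.1) | Cc1c(O)c2c(c([C@H](CC(C)C)C3=C(O)C(C)(C)C(=O)C(C)(C)C3=O)c1O)O[C@@H](c1ccccc1)CC2=O | target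

Total step count: 13.
Longest linear sequence: 11 steps (steps 1–4 and 7–13, from syncarpic acid); the cyclobutenone branch is steps 5–6.

Steps most likely to fail

Step 2, the one step beyond established precedent. The copper acetylide may add with poor facial discrimination, or turnover may stall because the diketonate product holds on to copper. The fallback uses known chemistry and sets out from 3. Conjugate addition of (trimethylsilyl)ethynylmagnesium bromide (THF, −40 °C) to this doubly activated alkylidene should give the racemic silylalkyne enol F1. Being a vinylogous acid, it is resolved by crystallising its 1-phenylethylammonium salt F2, the choice of amine antipode and solvent being settled by screening and the assignment by crystallography. The mirror-image enol F3 stays in the liquor. Acidification of the salt returns the route at 5.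

Step 7. Opening of the donor-substituted cyclobutenone may be slower than silyl migration in the siloxyalkyne. The hindered alkyne may also be outrun by ketene self-reaction, or the new phenol may be acylated by vinylketene. The fallback forms the Cα–C8 bond on a preformed ring instead, and again sets out from 3. Commercial 2-methylbenzene-1,3,5-triol F4 is silylated at the unhindered hydroxyl para to methyl (TIPSCl, imidazole) to give diol F5. Statistical monobenzylation (BnBr, K2CO3) gives phenol F6. Enantioselective Friedel–Crafts-type conjugate addition of this phenol, ortho to its free hydroxyl, to 3 under a chiral Lewis acid is a reaction type established for phloroglucinols and alkylidene syncarpic acids. It should give the enol phenol F7. Double benzylation (BnBr, Cs2CO3) rejoins the route at 25.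

Step 12. Insertion into the electron-rich, hindered chromone may be slow, so that protodeboronation or homocoupling consumes the boronic acid, or facial control may erode. The fallback sets out from 27. Claisen–Schmidt condensation with benzaldehyde (KOH, EtOH) gives the hydroxychalcone F8. Oxa-Michael closure through O8a (NaOAc, EtOH, reflux) follows. Because Cα is fixed, the C2 epimers are diastereomers, so 31 is separated by chromatography from the 2S epimer F9. The latter is re-equilibrated under the same conditions and recycled, and the route is rejoined at 31.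

Further compounds
F1 | step 2 | racemic 3-hydroxy-4,4,6,6-tetramethyl-2-[5-methyl-1-(trimethylsilyl)hex-1-yn-3-yl]cyclohex-2-ene-1,5-dione | C[Si](C)(C)C#CC(CC(C)C)C1=C(O)C(C)(C)C(=O)C(C)(C)C1=O
F2 | step 2 | 1-phenylethylammonium enolate of 5 (single amine enantiomer, its configuration not encoded in the SMILES) | C[Si](C)(C)C#C[C@H](CC(C)C)C1=C([O-])C(C)(C)C(=O)C(C)(C)C1=O.CC([NH3+])c1ccccc1
F3 | step 2 | enantiomer of 5 | C[Si](C)(C)C#C[C@@H](CC(C)C)C1=C(O)C(C)(C)C(=O)C(C)(C)C1=O
F4 | step 7 | 2-methylbenzene-1,3,5-triol | Cc1c(O)cc(O)cc1O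
F5 | step 7 | 2-methyl-5-[(triisopropylsilyl)oxy]benzene-1,3-diol | Cc1c(O)cc(O[Si](C(C)C)(C(C)C)C(C)C)cc1O
F6 | step 7 | 3-(benzyloxy)-2-methyl-5-[(triisopropylsilyl)oxy]phenol | Cc1c(OCc2ccccc2)cc(O[Si](C(C)C)(C(C)C)C(C)C)cc1O
F7 | step 7 | analogue of 24 with ring D as free enol | Cc1c(OCc2ccccc2)cc(O[Si](C(C)C)(C(C)C)C(C)C)c([C@H](CC(C)C)C3=C(O)C(C)(C)C(=O)C(C)(C)C3=O)c1O
F8 | step 12 | (E)-chalcone from 27 and benzaldehyde | Cc1c(OCc2ccccc2)c(C(=O)/C=C/c6ccccc6)c(O)c([C@H](CC(C)C)C3=C(OCc4ccccc4)C(C)(C)C(=O)C(C)(C)C3=O)c1OCc5ccccc5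
F9 | step 12 | (2S) epimer of 31 | Cc1c(OCc4ccccc4)c2c(c([C@H](CC(C)C)C3=C(OCc5ccccc5)C(C)(C)C(=O)C(C)(C)C3=O)c1OCc6ccccc6)O[C@H](c7ccccc7)CC2=O
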